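**Retrosynthetic overview** (locants of the 15-oxabicyclo[10.2.1]pentadecane skeleton)
1. The 10E-alkene comes last, by hydroxyl-directed trans-semihydrogenation of the macrocyclic 10-yne.
2. Key step: the C11–C12 bond is formed by a hydrogen-atom-transfer radical macrocyclisation. A tertiary α-oxy radical, generated from a 2,3-dihydrofuran, adds to a tethered alkynyl sulfone; this closes the 14-membered ring and sets the C12 quaternary centre (cis-bridged).
3. Ring order: the five-membered ether ring first (gold 5-endo cyclisation of a homopropargylic tertiary alcohol), then the 14-membered carbocycle.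
4. The C7–C8 ketone bond comes from a nickel radical acyl–alkyl coupling of a C2–C7 acid with a chiral iodohydrin made from (S)-2-methylglycidol (source of C9).
5. C1/C2 come from a Sharpless kinetic-resolution epoxidation followed by alkynyl opening; C5 from a copper-catalysed asymmetric conjugate addition to methyl crotonate.

Assumption: the two Grignard solutions and (S)-2-methylglycidol are bought; descriptors were derived from the given SMILES, which reads as (1S,2R,5S,9R,10E,12S).

Step 1
Reactants: 1 methyl (2E)-but-2-enoate; 2 but-3-en-1-ylmagnesium bromide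
Product: 3 methyl (3S)-3-methylhept-6-enoate
Conditions: CuI (2 mol%), Tol-BINAP (3 mol%, the antipode that delivers 3S), t-BuOMe, −40 °C; then 1 M HCl, 0 °C
Reagents that add atoms: none
Why: Copper-catalysed asymmetric conjugate (Michael) addition of a Grignard reagent to an enoate, in which the chiral bisphosphine–copper complex selects the enoate face and sets C3 (the other ligand antipode gives 3R; the sense is confirmed by optical rotation).

Step 2
Reactants: 3 methyl (3S)-3-methylhept-6-enoate
Product: 4 methyl (3S)-3-methyl-6-oxohexanoate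
Conditions: O3, CH2Cl2, −78 °C; then Me2S, −78 °C to rt
Reagents that add atoms: ozone [O-][O+]=O
Why: Ozonolysis with reductive work-up cleaves only the terminal alkene and leaves the remote stereocentre untouched.

Step 3
Reactants: 4 methyl (3S)-3-methyl-6-oxohexanoate; 5 prop-1-en-2-ylmagnesium bromide
Product: 6 methyl (3S,6RS)-6-hydroxy-3,7-dimethyloct-7-enoate (about 1:1 at C6)
Conditions: THF, −78 °C; aq. NH4Cl
Reagents that add atoms: none
Why: Grignard 1,2-addition is chemoselective for the aldehyde over the methyl ester at −78 °C; the new carbinol centre is deliberately unselective and is resolved in step 4.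

Step 4
Reactants: 6 methyl (3S,6RS)-6-hydroxy-3,7-dimethyloct-7-enoate
Product: 7 methyl (3S,6R)-6-hydroxy-3-methyl-6-[(2S)-2-methyloxiran-2-yl]hexanoate
Conditions: Ti(OiPr)4 (10 mol%), D-(−)-diisopropyl tartrate (15 mol%), t-BuOOH (0.55 equiv), 4 Å sieves, CH2Cl2, −20 °C; the unreacted (6S)-alcohol is removed by chromatography
Reagents that add atoms: tert-butyl hydroperoxide CC(C)(C)OO
Why: Sharpless asymmetric epoxidation run as a kinetic resolution, in which the D-tartrate catalyst epoxidises only the (6R)-alcohol and delivers oxygen anti to the chain (erythro), so the carbinol and the quaternary epoxide carbon are set together (maximum yield 50%).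

Step 5
Reactants: 7 methyl (3S,6R)-6-hydroxy-3-methyl-6-[(2S)-2-methyloxiran-2-yl]hexanoate; 8 3-methylbut-1-yne
Product: 10 (3S,6R,7S)-6,7-dihydroxy-3,7,11-trimethyldodec-9-ynoic acid, via methyl ester 9 (not isolated)
Conditions: 8 (3 equiv), n-BuLi, THF, −78 °C; BF3·OEt2; then 7, −78 °C; then LiOH, MeOH/H2O, rt; acidify to pH 3
Reagents that add atoms: lithium hydroxide [Li+].[OH-]
Why: Yamaguchi-type alkynylation, in which the alkynyl trifluoroborate opens the BF3-activated epoxide by SN2 attack at its CH2 terminus so that the quaternary C–O centre is retained, followed by saponification in the same pot.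

Step 6
Reactants: 10 (3S,6R,7S)-6,7-dihydroxy-3,7,11-trimethyldodec-9-ynoic acid
Product: 11 (3S,6R,7S)-6-(acetyloxy)-7-hydroxy-3,7,11-trimethyldodec-9-ynoic acid
Conditions: Ac2O (3 equiv), pyridine, DMAP (5 mol%), CH2Cl2, 0 °C; then aq. NaHCO3 (hydrolyses the mixed anhydride), acidify
Reagents that add atoms: acetic anhydride CC(=O)OC(C)=O
Why: Nucleophile-catalysed acylation takes the secondary alcohol and leaves the hindered tertiary alcohol free, with no change at any stereocentre.

Step 7
Reactants: 12 [(2S)-2-methyloxiran-2-yl]methanol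
Product: 14 (2S)-2-ethynyl-2-methyloxirane, via epoxy aldehyde 13 (not isolated)
Conditions: TEMPO (10 mol%), PhI(OAc)2, CH2Cl2, rt; then MeOH, K2CO3, dimethyl (1-diazo-2-oxopropyl)phosphonate, 0 °C to rt; the volatile product is carried on as a THF solution
Reagents that add atoms: dimethyl (1-diazo-2-oxopropyl)phosphonate CC(=O)C(=[N+]=[N-])P(=O)(OC)OC
Why: Oxoammonium oxidation followed by Seyferth–Gilbert (Ohira–Bestmann) homologation, in which the quaternary α-carbon cannot epimerise so the glycidol stereocentre is carried over unchanged.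

Step 8
Reactants: 14 (2S)-2-ethynyl-2-methyloxirane
Product: 16 (2S)-1-iodo-2-methyl-4-(trimethylsilyl)but-3-yn-2-ol, via silylated epoxide 15 (not isolated)
Conditions: n-BuLi, THF, −78 °C; Me3SiCl; then LiI, AcOH, THF, 0 °C
Reagents that add atoms: chlorotrimethylsilane C[Si](C)(C)Cl; lithium iodide [Li+].[I-]
Why: C-silylation of the acetylide and then SN2 opening of the 2,2-disubstituted epoxide by iodide at CH2, leaving the tertiary carbinol stereocentre intact.

Step 9
Reactants: 11 (3S,6R,7S)-6-(acetyloxy)-7-hydroxy-3,7,11-trimethyldodec-9-ynoic acid; 16 (2S)-1-iodo-2-methyl-4-(trimethylsilyl)but-3-yn-2-ol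
Product: 17 (3R,7S,10R,11S)-3,11-dihydroxy-3,7,11,15-tetramethyl-5-oxo-1-(trimethylsilyl)hexadeca-1,13-diyn-10-yl acetate
Conditions: Boc2O, MgCl2, Zn, Ni(acac)2 (10 mol%), 4,4′-di-tert-butyl-2,2′-bipyridine (12 mol%), THF/MeCN, 25 °C
Reagents that add atoms: none
Why: Nickel-catalysed reductive acyl–alkyl cross-electrophile coupling, in which the β-hydroxyalkyl radical from the iodide is captured by the acyl–nickel species formed from the in situ mixed anhydride, giving the tertiary aldol without a basic enolate and without touching the acetate or any stereocentre.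

Step 10
Reactants: 17 (3R,7S,10R,11S)-3,11-dihydroxy-3,7,11,15-tetramethyl-5-oxo-1-(trimethylsilyl)hexadeca-1,13-diyn-10-yl acetate
Product: 18 (3R,7S,10R,11S)-3,11-dihydroxy-3,7,11,15-tetramethyl-5-oxohexadeca-1,13-diyn-10-yl acetate
Conditions: Bu4NF, AcOH (1:1), THF, 0 °C
Reagents that add atoms: none
Why: Buffered fluoride protodesilylation frees the terminal alkyne without retro-aldol cleavage of the tertiary β-hydroxy ketone or loss of the acetate.

Step 11
Reactants: 18 (3R,7S,10R,11S)-3,11-dihydroxy-3,7,11,15-tetramethyl-5-oxohexadeca-1,13-diyn-10-yl acetate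
Product: 20 (3R,7S,10R,11S)-3,11-dihydroxy-3,7,11,15-tetramethyl-1-(4-methylbenzenesulfonyl)-5-oxohexadeca-1,13-diyn-10-yl acetate, via iodovinyl sulfone 19 (not isolated)
Conditions: 4-methylbenzenesulfonyl iodide (1.05 equiv), CH2Cl2, visible light, rt; then K2CO3, acetone, rt to 40 °C
Reagents that add atoms: 4-methylbenzenesulfonyl iodide Cc1ccc(cc1)S(=O)(=O)I
Why: Radical-chain iodosulfonylation, in which the sulfonyl radical adds to the terminal alkyne much faster than to the hindered internal one, followed by E1cB loss of HI to give the alkynyl sulfone.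

Step 12
Reactants: 20 (3R,7S,10R,11S)-3,11-dihydroxy-3,7,11,15-tetramethyl-1-(4-methylbenzenesulfonyl)-5-oxohexadeca-1,13-diyn-10-yl acetate
Product: 22 (1S,2R,5S,9R,12S)-9-hydroxy-1,5,9-trimethyl-7-oxo-12-(propan-2-yl)-15-oxabicyclo[10.2.1]pentadec-10-yn-2-yl acetate, via dihydrofuran 21 (not isolated)
Conditions: [(t-Bu)2(2-biphenylyl)P]Au(NCMe)SbF6 (2 mol%), THF, rt; Et3N; then syringe-pump addition (10 h) to Fe(acac)3 (30 mol%), Ph(i-PrO)SiH2 (3 equiv), THF/i-PrOH 4:1, 40 °C, final 2 mM
Reagents that add atoms: none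
Why: Proposed new method: gold 5-endo-dig cycloisomerisation gives the enol ether, an iron hydride then transfers H• to its β-carbon to give the tertiary α-oxy radical, which adds 14-endo to the sulfonyl-bearing alkyne carbon and expels the sulfonyl radical (returned to the cycle by divalent iron); the chain anchored on the neighbouring quaternary carbon can only reach the radical from its own face, so the new quaternary centre forms cis-bridged (12S), and the closest known reactions are the intermolecular iron/silane hydroalkynylation of alkenes with alkynyl sulfones, iron/silane olefin cross-coupling of enol ethers, and photoredox radical macrocyclisations.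

Step 13
Reactants: 22 (1S,2R,5S,9R,12S)-9-hydroxy-1,5,9-trimethyl-7-oxo-12-(propan-2-yl)-15-oxabicyclo[10.2.1]pentadec-10-yn-2-yl acetate
Product: 23 (1S,2R,5S,9R,10E,12S)-9-hydroxy-1,5,9-trimethyl-7-oxo-12-(propan-2-yl)-15-oxabicyclo[10.2.1]pentadec-10-en-2-yl acetate
Conditions: [(C5Me5)RuCl]4 (5 mol% Ru), H2 (1 atm), CH2Cl2, rt
Reagents that add atoms: none
Why: Hydroxyl-directed ruthenium-catalysed trans-hydrogenation delivers the E-alkene directly; ketone and acetate are inert, and with no allylic hydrogens on either side isomerisation is impossible.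

**Compound list**
1 | methyl (2E)-but-2-enoate | C/C=C/C(=O)OC | starting material
2 | but-3-en-1-ylmagnesium bromide | C=CCC[Mg]Br | starting material
3 | methyl (3S)-3-methylhept-6-enoate | C=CCC[C@H](C)CC(=O)OC | intermediate
4 | methyl (3S)-3-methyl-6-oxohexanoate | O=CCC[C@H](C)CC(=O)OC | intermediate
5 | prop-1-en-2-ylmagnesium bromide | CC(=C)[Mg]Br | starting material
6 | methyl (3S,6RS)-6-hydroxy-3,7-dimethyloct-7-enoate | C=C(C)C(O)CC[C@H](C)CC(=O)OC | intermediate
7 | methyl (3S,6R)-6-hydroxy-3-methyl-6-[(2S)-2-methyloxiran-2-yl]hexanoate | COC(=O)C[C@@H](C)CC[C@@H](O)[C@]1(C)CO1 | intermediate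
8 | 3-methylbut-1-yne | CC(C)C#C | starting material
9 | methyl (3S,6R,7S)-6,7-dihydroxy-3,7,11-trimethyldodec-9-ynoate | COC(=O)C[C@@H](C)CC[C@@H](O)[C@@](C)(O)CC#CC(C)C | intermediate
10 | (3S,6R,7S)-6,7-dihydroxy-3,7,11-trimethyldodec-9-ynoic acid | OC(=O)C[C@@H](C)CC[C@@H](O)[C@@](C)(O)CC#CC(C)C | intermediate
11 | (3S,6R,7S)-6-(acetyloxy)-7-hydroxy-3,7,11-trimethyldodec-9-ynoic acid | OC(=O)C[C@@H](C)CC[C@@H](OC(C)=O)[C@@](C)(O)CC#CC(C)C | intermediate
12 | [(2S)-2-methyloxiran-2-yl]methanol | C[C@]1(CO)CO1 | starting material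
13 | (2R)-2-methyloxirane-2-carbaldehyde | C[C@]1(C=O)CO1 | intermediate
14 | (2S)-2-ethynyl-2-methyloxirane | C[C@]1(C#C)CO1 | intermediate
15 | trimethyl{[(2S)-2-methyloxiran-2-yl]ethynyl}silane | C[C@]1(C#C[Si](C)(C)C)CO1 | intermediate
16 | (2S)-1-iodo-2-methyl-4-(trimethylsilyl)but-3-yn-2-ol | C[C@](O)(C#C[Si](C)(C)C)CI | intermediate
17 | (3R,7S,10R,11S)-3,11-dihydroxy-3,7,11,15-tetramethyl-5-oxo-1-(trimethylsilyl)hexadeca-1,13-diyn-10-yl acetate | CC(=O)O[C@H](CC[C@H](C)CC(=O)C[C@@](C)(O)C#C[Si](C)(C)C)[C@@](C)(O)CC#CC(C)C | intermediate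
18 | (3R,7S,10R,11S)-3,11-dihydroxy-3,7,11,15-tetramethyl-5-oxohexadeca-1,13-diyn-10-yl acetate | CC(=O)O[C@H](CC[C@H](C)CC(=O)C[C@@](C)(O)C#C)[C@@](C)(O)CC#CC(C)C | intermediate
19 | (1E,3R,7S,10R,11S)-3,11-dihydroxy-2-iodo-3,7,11,15-tetramethyl-1-(4-methylbenzenesulfonyl)-5-oxohexadec-1-en-13-yn-10-yl acetate | CC(=O)O[C@H](CC[C@H](C)CC(=O)C[C@@](C)(O)/C(I)=C\S(=O)(=O)c1ccc(C)cc1)[C@@](C)(O)CC#CC(C)C | intermediate
20 | (3R,7S,10R,11S)-3,11-dihydroxy-3,7,11,15-tetramethyl-1-(4-methylbenzenesulfonyl)-5-oxohexadeca-1,13-diyn-10-yl acetate | CC(=O)O[C@H](CC[C@H](C)CC(=O)C[C@@](C)(O)C#CS(=O)(=O)c1ccc(C)cc1)[C@@](C)(O)CC#CC(C)C | intermediate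
21 | (1R,4S,8R)-8-hydroxy-4,8-dimethyl-1-[(2S)-2-methyl-5-(propan-2-yl)-2,3-dihydrofuran-2-yl]-10-(4-methylbenzenesulfonyl)-6-oxodec-9-yn-1-yl acetate | CC(=O)O[C@H](CC[C@H](C)CC(=O)C[C@@](C)(O)C#CS(=O)(=O)c1ccc(C)cc1)[C@]1(C)CC=C(C(C)C)O1 | intermediate
22 | (1S,2R,5S,9R,12S)-9-hydroxy-1,5,9-trimethyl-7-oxo-12-(propan-2-yl)-15-oxabicyclo[10.2.1]pentadec-10-yn-2-yl acetate | CC(=O)O[C@@H]1CC[C@H](C)CC(=O)C[C@@](C)(O)C#C[C@@]2(C(C)C)CC[C@]1(C)O2 | intermediate
23 | (1S,2R,5S,9R,10E,12S)-9-hydroxy-1,5,9-trimethyl-7-oxo-12-(propan-2-yl)-15-oxabicyclo[10.2.1]pentadec-10-en-2-yl acetate | CC(=O)O[C@@H]1CC[C@H](C)CC(=O)C[C@@](C)(O)/C=C/[C@@]2(C(C)C)CC[C@]1(C)O2 | target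

**Step count**
Total: 13 steps. Longest linear sequence: 11 steps (steps 1–6 and 9–13); steps 7–8 run in parallel.

**Three steps most likely to fail**

Step 12 (radical macrocyclisation). The slow 14-membered closure competes with reduction of the α-oxy radical or its oxidation to the oxocarbenium ion. The fallback sets out from 20 and comes back at 22. After the same gold cycloisomerisation, benzeneselenol is added across the enol ether (cat. pyridinium tosylate, CH2Cl2, −20 °C) to give the 5-(phenylselanyl)oxolane F1 (both epimers, which does not matter). Photolysis with (Bu3Sn)2 in benzene at 2 mM then generates the same radical by selenium-group transfer in a medium with no hydride donor and no oxidant, and it closes onto the alkynyl sulfone to give 22.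

Step 9 (nickel acyl–alkyl coupling with a free β-hydroxy iodide). Zinc-induced β-elimination or side reactions of the internal alkyne could erode it. The fallback is a polar acylation; it sets out from 11 and from 15 (isolated for this purpose) and comes back at 17. Acid 11 is converted with carbonyldiimidazole into the acyl imidazolide F2. Epoxide 15 is opened with PhSO2Na (DMF, 60 °C) to the β-hydroxy sulfone F3. The dianion of F3 (LDA, THF, −78 °C) is added to F2 (one extra equivalent of base for its free hydroxyl) to give the β-keto sulfone F4, which SmI2 (THF/MeOH, −78 °C) desulfonylates to 17.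

Step 13 (trans-hydrogenation of an alkyne flanked by two quaternary carbons). It may stall or over-reduce. The fallback sets out from 22 and comes back at 23. Hydroxyl-directed trans-hydrostannation (Bu3SnH, [(C5Me5)RuCl]4, CH2Cl2) gives the α-stannyl alkene F5. Protodestannation with copper thiophene-2-carboxylate (CuO2CC4H3S, DMF, rt) then gives the E-alkene 23 with retention of geometry.

**Further compounds**
F1 | step 12 | (1R,4S,8R)-8-hydroxy-4,8-dimethyl-1-[(2S,5RS)-2-methyl-5-(phenylselanyl)-5-(propan-2-yl)oxolan-2-yl]-10-(4-methylbenzenesulfonyl)-6-oxodec-9-yn-1-yl acetate | CC(=O)O[C@H](CC[C@H](C)CC(=O)C[C@@](C)(O)C#CS(=O)(=O)c1ccc(C)cc1)[C@]1(C)CCC(C(C)C)([Se]c2ccccc2)O1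
F2 | step 9 | (3S,6R,7S)-7-hydroxy-1-(1H-imidazol-1-yl)-3,7,11-trimethyl-1-oxododec-9-yn-6-yl acetate | CC(=O)O[C@H](CC[C@H](C)CC(=O)n1ccnc1)[C@@](C)(O)CC#CC(C)C
F3 | step 9 | (2S)-1-(benzenesulfonyl)-2-methyl-4-(trimethylsilyl)but-3-yn-2-ol | C[C@](O)(C#C[Si](C)(C)C)CS(=O)(=O)c1ccccc1
F4 | step 9 | (3S,4RS,7S,10R,11S)-4-(benzenesulfonyl)-3,11-dihydroxy-3,7,11,15-tetramethyl-5-oxo-1-(trimethylsilyl)hexadeca-1,13-diyn-10-yl acetate | CC(=O)O[C@H](CC[C@H](C)CC(=O)C([C@@](C)(O)C#C[Si](C)(C)C)S(=O)(=O)c1ccccc1)[C@@](C)(O)CC#CC(C)C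
F5 | step 13 | (1S,2R,5S,9R,10Z,12S)-9-hydroxy-1,5,9-trimethyl-7-oxo-12-(propan-2-yl)-10-(tributylstannyl)-15-oxabicyclo[10.2.1]pentadec-10-en-2-yl acetate | CC(=O)O[C@@H]1CC[C@H](C)CC(=O)C[C@@](C)(O)/C([Sn](CCCC)(CCCC)CCCC)=C/[C@@]2(C(C)C)CC[C@]1(C)O2
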